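## Retrosynthetic overview
1. The central CH2–CH2 bond is cut last: Julia–Kocienski union of hydroazulene tetrazolyl sulfone 24 (C15) with benzoxepane aldehyde 40 (C15), then diimide reduction and end-game adjustment at C-7 (ketone, then MeMgBr).
2. Hydroazulene half: the six-membered ring is made first (Robinson annulation, then asymmetric conjugate addition), enlarged to the seven-membered ring (Ito–Saegusa), and the cyclopentanol is closed last (SmI2); CBS reduction and Wittig–Still rearrangement place the C-5 arm.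
3. Benzoxepane half: the cyclohexenone comes from an organocatalytic Michael/aldol sequence; cuprate addition/allylation and a bulky hydride set the ring centres; the oxepane is closed last by 7-endo opening of a Shi epoxide.

Assumption: the SMILES is taken literally, i.e. a cis-fused oxepane–cyclohexane unit (3S,5aS,6S,7R,9aR) and a cis-fused hydroazulene (1S,3aS,5R,8aS); locants in names follow azulene and 1-benzoxepine numbering.

## Hydroazulene half (steps 1–15)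

Step 1
Reactants: 1 but-3-en-2-one
Product: 3 2-(2-bromoethyl)-2-methyl-1,3-dioxolane, via 4-bromobutan-2-one 2 (not isolated)
Conditions: HBr (gas), CH2Cl2, 0 °C; then HOCH2CH2OH, p-TsOH (cat.), rt
Reagents that add atoms: hydrogen bromide, Br; ethane-1,2-diol, OCCO
Why: Conjugate hydrobromination of the enone followed by ketalisation in the same pot masks the ketone for the organometallic steps.

Step 2
Reactants: 3 2-(2-bromoethyl)-2-methyl-1,3-dioxolane
Product: 5 [2-(2-methyl-1,3-dioxolan-2-yl)ethyl][(trimethylsilyl)methyl]zinc, via Grignard reagent 4 (not isolated)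
Conditions: Mg, THF, 25 °C; then added to Me3SiCH2ZnCl (1.0 equiv, premade from Me3SiCH2MgCl and ZnCl2, Et2O, 0 °C); 1,4-dioxane, filtration; used as toluene solution
Reagents that add atoms: zinc dichloride, Cl[Zn]Cl; [(trimethylsilyl)methyl]magnesium chloride, C[Si](C)(C)C[Mg]Cl
Why: Grignard formation and magnesium-to-zinc transmetalation onto (trimethylsilyl)methylzinc chloride give a mixed diorganozinc that carries one transferable alkyl group and one non-transferable (trimethylsilyl)methyl group, and the magnesium halides are removed as their dioxane complexes so that the copper-catalysed addition runs salt-free.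

Step 3
Reactants: 6 2-methylpropanal; 7 pent-1-en-3-one
Product: 9 2,4,4-trimethylcyclohex-2-en-1-one, via 2,2-dimethyl-5-oxoheptanal 8 (not isolated)
Conditions: H2SO4 (cat.), 45 °C; then toluene, reflux, Dean–Stark
Reagents that add atoms: none
Why: Robinson annulation (acid-catalysed Michael addition, then aldol condensation of the ethyl ketone CH2 onto the non-enolisable aldehyde); no stereocentre is formed.

Step 4
Reactants: 9 2,4,4-trimethylcyclohex-2-en-1-one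
Product: 10 2,4,4-trimethylcyclohexa-2,5-dien-1-one
Conditions: IBX, DMSO–toluene, 80 °C
Reagents that add atoms: none
Why: IBX dehydrogenation through the only available enol gives the cross-conjugated dienone; the quaternary C-4 prevents aromatisation.

Step 5
Reactants: 10 2,4,4-trimethylcyclohexa-2,5-dien-1-one; 5 [2-(2-methyl-1,3-dioxolan-2-yl)ethyl][(trimethylsilyl)methyl]zinc
Product: 12 trimethyl({(3S)-4,4,6-trimethyl-3-[2-(2-methyl-1,3-dioxolan-2-yl)ethyl]cyclohexa-1,5-dien-1-yl}oxy)silane, via zinc enolate 11 (not isolated)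
Conditions: 5 (1.3 equiv), Cu(OTf)2 (2 mol %), (R,S,S)-binaphthyl bis(1-phenylethyl)phosphoramidite (4 mol %), toluene, −30 °C; then Me3SiOTf, −30 to 0 °C
Reagents that add atoms: trimethylsilyl trifluoromethanesulfonate, C[Si](C)(C)OS(=O)(=O)C(F)(F)F
Why: Feringa-type copper-catalysed asymmetric conjugate addition transfers only the functionalised alkyl group of the mixed zinc reagent (the (trimethylsilyl)methyl group stays on zinc) to the α-unsubstituted enone half, the ligand antipode fixes the new centre as (S) (later C-3a), and O-silylation of the zinc enolate fixes the enol regiochemistry.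

Step 6
Reactants: 12 trimethyl({(3S)-4,4,6-trimethyl-3-[2-(2-methyl-1,3-dioxolan-2-yl)ethyl]cyclohexa-1,5-dien-1-yl}oxy)silane
Product: 13 trimethyl({(1R,5S,6S)-2,4,4-trimethyl-5-[2-(2-methyl-1,3-dioxolan-2-yl)ethyl]bicyclo[4.1.0]hept-2-en-1-yl}oxy)silane
Conditions: Et2Zn, CH2I2, CH2Cl2, 0 °C
Reagents that add atoms: diiodomethane, ICI
Why: Simmons–Smith (Furukawa) cyclopropanation takes the electron-rich silyl enol ether double bond, anti to the neighbouring side chain; the two new centres are lost again in step 7.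

Step 7
Reactants: 13 trimethyl({(1R,5S,6S)-2,4,4-trimethyl-5-[2-(2-methyl-1,3-dioxolan-2-yl)ethyl]bicyclo[4.1.0]hept-2-en-1-yl}oxy)silane
Product: 15 (5S)-2,4,4-trimethyl-5-[2-(2-methyl-1,3-dioxolan-2-yl)ethyl]cyclohepta-2,6-dien-1-one, via β-chloro ketone 14 (not isolated)
Conditions: FeCl3 (2.2 equiv), DMF, 0 °C to rt; then NaOAc, MeOH, reflux
Reagents that add atoms: none
Why: Ito–Saegusa ring expansion: FeCl3 oxidation cleaves the internal cyclopropane bond to a ring-enlarged β-keto radical that is chlorinated, and E1cB loss of HCl gives the cycloheptadienone; the ketal side chain offers no radical acceptor and the (5S) centre is untouched.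

Step 8
Reactants: 15 (5S)-2,4,4-trimethyl-5-[2-(2-methyl-1,3-dioxolan-2-yl)ethyl]cyclohepta-2,6-dien-1-one
Product: 16 (5S)-2,4,4-trimethyl-5-(3-oxobutyl)cyclohepta-2,6-dien-1-one
Conditions: PPTS, acetone–H2O, 50 °C
Reagents that add atoms: water, O
Why: Mild acid-catalysed ketal hydrolysis frees the methyl ketone without touching the dienone.

Step 9
Reactants: 16 (5S)-2,4,4-trimethyl-5-(3-oxobutyl)cyclohepta-2,6-dien-1-one
Product: 17 (1S,3aS,8aS)-1-hydroxy-1,4,4,6-tetramethyl-2,3,3a,4,8,8a-hexahydroazulen-7(1H)-one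
Conditions: SmI2 (2.2 equiv), HMPA, t-BuOH, THF, −78 °C
Reagents that add atoms: none
Why: SmI2 ketyl–olefin (reductive ketone–enone) 5-exo cyclisation: the tether delivers C-1 to the unsubstituted enone β-carbon on the face of the side chain (cis fusion, C-8a) and the samarium-bound oxygen turns away from the CH2C=O branch (C-1 hydroxyl trans to C-8).

Step 10
Reactants: 17 (1S,3aS,8aS)-1-hydroxy-1,4,4,6-tetramethyl-2,3,3a,4,8,8a-hexahydroazulen-7(1H)-one
Product: 18 (1S,3aS,8aS)-1,4,4,6-tetramethyl-1-[(triethylsilyl)oxy]-2,3,3a,4,8,8a-hexahydroazulen-7(1H)-one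
Conditions: Et3SiOTf, 2,6-lutidine, CH2Cl2, −78 to 0 °C
Reagents that add atoms: triethylsilyl trifluoromethanesulfonate, CC[Si](CC)(CC)OS(=O)(=O)C(F)(F)F
Why: Silylation of the tertiary alcohol with the silyl triflate protects it through the base-mediated steps that follow.

Step 11
Reactants: 18 (1S,3aS,8aS)-1,4,4,6-tetramethyl-1-[(triethylsilyl)oxy]-2,3,3a,4,8,8a-hexahydroazulen-7(1H)-one
Product: 19 (1S,3aS,7R,8aS)-1,4,4,6-tetramethyl-1-[(triethylsilyl)oxy]-1,2,3,3a,4,7,8,8a-octahydroazulen-7-ol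
Conditions: (S)-2-methyl-CBS-oxazaborolidine (20 mol %), BH3·THF, THF, −20 °C
Reagents that add atoms: none
Why: Corey–Bakshi–Shibata reduction of the 2-methyl enone (alkene side as the large group) is reagent-controlled and gives the (7R) allylic alcohol, hydroxyl on the face opposite to H-8a.

Step 12
Reactants: 19 (1S,3aS,7R,8aS)-1,4,4,6-tetramethyl-1-[(triethylsilyl)oxy]-1,2,3,3a,4,7,8,8a-octahydroazulen-7-ol
Product: 20 tributyl[({(1S,3aS,7R,8aS)-1,4,4,6-tetramethyl-1-[(triethylsilyl)oxy]-1,2,3,3a,4,7,8,8a-octahydroazulen-7-yl}oxy)methyl]stannane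
Conditions: KH, Bu3SnCH2I, THF, 0 °C to rt
Reagents that add atoms: tributyl(iodomethyl)stannane, CCCC[Sn](CCCC)(CCCC)CI
Why: Williamson etherification of the potassium alkoxide installs the stannylmethyl ether needed for the rearrangement.

Step 13
Reactants: 20 tributyl[({(1S,3aS,7R,8aS)-1,4,4,6-tetramethyl-1-[(triethylsilyl)oxy]-1,2,3,3a,4,7,8,8a-octahydroazulen-7-yl}oxy)methyl]stannane
Product: 22 {(1S,3aS,5R,8aS)-1,4,4,6-tetramethyl-1-[(triethylsilyl)oxy]-1,2,3,3a,4,5,8,8a-octahydroazulen-5-yl}methanol, via lithiomethyl ether 21 (not isolated)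
Conditions: n-BuLi, THF, −78 to −40 °C; aq. NH4Cl
Reagents that add atoms: none
Why: Wittig–Still [2,3]-sigmatropic rearrangement: tin–lithium exchange, then a suprafacial shift carries the CH2O unit from O-7 to C-5 on the same face (5R) and moves the double bond to C6=C7.

Step 14
Reactants: 22 {(1S,3aS,5R,8aS)-1,4,4,6-tetramethyl-1-[(triethylsilyl)oxy]-1,2,3,3a,4,5,8,8a-octahydroazulen-5-yl}methanol
Product: 23 1-phenyl-5-[({(1S,3aS,5R,8aS)-1,4,4,6-tetramethyl-1-[(triethylsilyl)oxy]-1,2,3,3a,4,5,8,8a-octahydroazulen-5-yl}methyl)sulfanyl]-1H-tetrazole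
Conditions: 1-phenyl-1H-tetrazole-5-thiol, PPh3, DIAD, THF, 0 °C to rt
Reagents that add atoms: 1-phenyl-1H-tetrazole-5-thiol, Sc1nnnn1-c1ccccc1
Why: Mitsunobu thioetherification of the primary alcohol; no stereocentre is involved.

Step 15
Reactants: 23 1-phenyl-5-[({(1S,3aS,5R,8aS)-1,4,4,6-tetramethyl-1-[(triethylsilyl)oxy]-1,2,3,3a,4,5,8,8a-octahydroazulen-5-yl}methyl)sulfanyl]-1H-tetrazole
Product: 24 1-phenyl-5-[({(1S,3aS,5R,8aS)-1,4,4,6-tetramethyl-1-[(triethylsilyl)oxy]-1,2,3,3a,4,5,8,8a-octahydroazulen-5-yl}methyl)sulfonyl]-1H-tetrazole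
Conditions: (NH4)6Mo7O24·4H2O (cat.), 30% H2O2, EtOH, 0 °C to rt
Reagents that add atoms: hydrogen peroxide, OO
Why: Molybdate-catalysed peroxide oxidation takes the sulfide to the sulfone and leaves the hindered trisubstituted alkene alone.

## Benzoxepane half (steps 16–28)

Step 16
Reactants: 25 1,4-dioxane-2,5-diol
Product: 26 [(tert-butyldimethylsilyl)oxy]acetaldehyde
Conditions: t-BuMe2SiCl, imidazole, CH2Cl2, rt
Reagents that add atoms: tert-butyl(chloro)dimethylsilane, CC(C)(C)[Si](C)(C)Cl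
Why: The dimer is in equilibrium with glycolaldehyde, whose hydroxyl is silylated to give two equivalents of the monomeric aldehyde.

Step 17
Reactants: 26 [(tert-butyldimethylsilyl)oxy]acetaldehyde; 7 pent-1-en-3-one
Product: 27 (2S)-2-[(tert-butyldimethylsilyl)oxy]-5-oxoheptanal
Conditions: (R)-2-[methoxy(diphenyl)methyl]pyrrolidine (5 mol %), ethyl 3,4-dihydroxybenzoate (20 mol %), neat, 4 °C
Reagents that add atoms: none
Why: Enamine-catalysed Michael addition of the aldehyde to the vinyl ketone; the diarylprolinol ether shields one enamine face and sets the silyloxy-bearing centre as (S).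

Step 18
Reactants: 27 (2S)-2-[(tert-butyldimethylsilyl)oxy]-5-oxoheptanal
Product: 28 (4S)-4-[(tert-butyldimethylsilyl)oxy]-2-methylcyclohex-2-en-1-one
Conditions: p-TsOH·H2O (cat.), toluene, 60 °C
Reagents that add atoms: none
Why: Intramolecular aldol condensation of the ethyl ketone CH2 onto the aldehyde (the only mode that gives a six-membered ring) forms the 2-methyl enone; the stereocentre becomes the γ-carbon and is not enolised.

Step 19
Reactants: 28 (4S)-4-[(tert-butyldimethylsilyl)oxy]-2-methylcyclohex-2-en-1-one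
Product: 30 (2S,3S,4S)-4-[(tert-butyldimethylsilyl)oxy]-3-{[dimethyl(phenyl)silyl]methyl}-2-methyl-2-(prop-2-en-1-yl)cyclohexan-1-one, via magnesium enolate 29 (not isolated)
Conditions: PhMe2SiCH2MgCl (2.2 equiv), CuI (1.1 equiv), THF, −40 °C; 28, −78 °C; then allyl bromide, HMPA, −78 to −20 °C
Reagents that add atoms: {[dimethyl(phenyl)silyl]methyl}magnesium chloride, C[Si](C)(C[Mg]Cl)c1ccccc1; 3-bromoprop-1-ene, C=CCBr
Why: Cuprate conjugate addition anti to the γ-silyloxy group, then allylation of the regiodefined enolate anti to the new β-substituent (three-component coupling), builds the quaternary centre with methyl cis to the silylmethyl arm.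

Step 20
Reactants: 30 (2S,3S,4S)-4-[(tert-butyldimethylsilyl)oxy]-3-{[dimethyl(phenyl)silyl]methyl}-2-methyl-2-(prop-2-en-1-yl)cyclohexan-1-one
Product: 32 (2S,3S,4S)-4-[(tert-butyldimethylsilyl)oxy]-3-{[dimethyl(phenyl)silyl]methyl}-2-(3-hydroxypropyl)-2-methylcyclohexan-1-one, via alkylborane 31 (not isolated)
Conditions: 9-BBN, THF, rt; then NaOH, 30% H2O2, 0 °C
Reagents that add atoms: hydrogen peroxide, OO
Why: Anti-Markovnikov hydroboration–oxidation of the terminal alkene; the neopentyl ketone is too hindered to be reduced by 9-BBN.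

Step 21
Reactants: 32 (2S,3S,4S)-4-[(tert-butyldimethylsilyl)oxy]-3-{[dimethyl(phenyl)silyl]methyl}-2-(3-hydroxypropyl)-2-methylcyclohexan-1-one
Product: 33 3-[(1S,2S,3S)-3-[(tert-butyldimethylsilyl)oxy]-2-{[dimethyl(phenyl)silyl]methyl}-1-methyl-6-oxocyclohexyl]propanal
Conditions: Dess–Martin periodinane, NaHCO3, CH2Cl2, 0 °C to rt
Reagents that add atoms: none
Why: Dess–Martin oxidation of the primary alcohol under buffered, non-enolising conditions.

Step 22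
Reactants: 33 3-[(1S,2S,3S)-3-[(tert-butyldimethylsilyl)oxy]-2-{[dimethyl(phenyl)silyl]methyl}-1-methyl-6-oxocyclohexyl]propanal
Product: 34 (2S,3S,4S)-4-[(tert-butyldimethylsilyl)oxy]-3-{[dimethyl(phenyl)silyl]methyl}-2-methyl-2-(4-methylpent-3-en-1-yl)cyclohexan-1-one
Conditions: i-PrPPh3I, n-BuLi, THF, 0 °C; then 33, −78 to 0 °C
Reagents that add atoms: triphenyl(propan-2-yl)phosphonium iodide, CC(C)[P+](c1ccccc1)(c1ccccc1)c1ccccc1.[I-]
Why: Wittig olefination is chemoselective for the aldehyde over the hindered ketone and installs the trisubstituted alkene.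

Step 23
Reactants: 34 (2S,3S,4S)-4-[(tert-butyldimethylsilyl)oxy]-3-{[dimethyl(phenyl)silyl]methyl}-2-methyl-2-(4-methylpent-3-en-1-yl)cyclohexan-1-one
Product: 35 (1R,2S,3S,4S)-4-[(tert-butyldimethylsilyl)oxy]-3-{[dimethyl(phenyl)silyl]methyl}-2-methyl-2-(4-methylpent-3-en-1-yl)cyclohexan-1-ol
Conditions: LiBH(s-Bu)3, THF, −78 to −20 °C; aq. NH4Cl
Reagents that add atoms: none
Why: The chair is locked with the arm and silyloxy group equatorial and the ring methyl axial, so the bulky borohydride attacks equatorially and gives the axial (1R) alcohol cis to the side chain.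

Step 24
Reactants: 35 (1R,2S,3S,4S)-4-[(tert-butyldimethylsilyl)oxy]-3-{[dimethyl(phenyl)silyl]methyl}-2-methyl-2-(4-methylpent-3-en-1-yl)cyclohexan-1-ol
Product: 36 (1R,2S,3S,4S)-4-[(tert-butyldimethylsilyl)oxy]-2-{2-[(2S)-3,3-dimethyloxiran-2-yl]ethyl}-3-{[dimethyl(phenyl)silyl]methyl}-2-methylcyclohexan-1-ol
Conditions: ent-Shi ketone (enantiomer of the D-fructose-derived ketone, 30 mol %), Oxone (2KHSO5·KHSO4·K2SO4), K2CO3, Bu4NHSO4, Na2B4O7 buffer, MeCN–CH2(OMe)2–H2O, 0 °C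
Reagents that add atoms: potassium peroxymonosulfate, [K+].[O-]S(=O)(=O)OO
Why: Shi asymmetric epoxidation of the trisubstituted alkene by the chiral dioxirane is reagent-controlled and gives the (S) epoxide.

Step 25
Reactants: 36 (1R,2S,3S,4S)-4-[(tert-butyldimethylsilyl)oxy]-2-{2-[(2S)-3,3-dimethyloxiran-2-yl]ethyl}-3-{[dimethyl(phenyl)silyl]methyl}-2-methylcyclohexan-1-ol
Product: 37 (3S,5aS,6S,7S,9aR)-7-[(tert-butyldimethylsilyl)oxy]-6-{[dimethyl(phenyl)silyl]methyl}-2,2,5a-trimethyldecahydro-1-benzoxepin-3-ol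
Conditions: camphorsulfonic acid (10 mol %), CH2Cl2, −20 to 0 °C
Reagents that add atoms: none
Why: Acid-catalysed 7-endo epoxide opening: the axial hydroxyl attacks the tertiary (Markovnikov) epoxide carbon, so the cis-fused oxepane forms and C-3 keeps its (S) configuration.

Step 26
Reactants: 37 (3S,5aS,6S,7S,9aR)-7-[(tert-butyldimethylsilyl)oxy]-6-{[dimethyl(phenyl)silyl]methyl}-2,2,5a-trimethyldecahydro-1-benzoxepin-3-ol
Product: 38 (3S,5aS,6S,7S,9aR)-7-[(tert-butyldimethylsilyl)oxy]-6-{[dimethyl(phenyl)silyl]methyl}-2,2,5a-trimethyldecahydro-1-benzoxepin-3-yl acetate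
Conditions: Ac2O, pyridine, DMAP (cat.), CH2Cl2, rt
Reagents that add atoms: acetic anhydride, CC(=O)OC(C)=O
Why: DMAP-catalysed acetylation protects the C-3 alcohol with a group that survives fluoride and oxidation and is removed by the final Grignard step.

Step 27
Reactants: 38 (3S,5aS,6S,7S,9aR)-7-[(tert-butyldimethylsilyl)oxy]-6-{[dimethyl(phenyl)silyl]methyl}-2,2,5a-trimethyldecahydro-1-benzoxepin-3-yl acetate
Product: 39 (3S,5aS,6R,7S,9aR)-7-[(tert-butyldimethylsilyl)oxy]-6-(hydroxymethyl)-2,2,5a-trimethyldecahydro-1-benzoxepin-3-yl acetate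
Conditions: KBr, AcOOH, NaOAc, AcOH, 0 °C to rt
Reagents that add atoms: peracetic acid, CC(=O)OO
Why: Fleming–Tamao oxidation (ipso-bromodesilylation of the phenyl group, then peracid-induced carbon-to-oxygen shift) unmasks the hydroxymethyl arm; the molecule has no alkene at this stage and C-6 is unchanged spatially (the descriptor changes only by priority).

Step 28
Reactants: 39 (3S,5aS,6R,7S,9aR)-7-[(tert-butyldimethylsilyl)oxy]-6-(hydroxymethyl)-2,2,5a-trimethyldecahydro-1-benzoxepin-3-yl acetate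
Product: 40 (3S,5aS,6S,7S,9aR)-7-[(tert-butyldimethylsilyl)oxy]-6-formyl-2,2,5a-trimethyldecahydro-1-benzoxepin-3-yl acetate
Conditions: Dess–Martin periodinane, NaHCO3, CH2Cl2, 0 °C to rt
Reagents that add atoms: none
Why: Dess–Martin oxidation gives the aldehyde without epimerisation; the equatorial formyl group is also the thermodynamically preferred epimer.

## Union and end game (steps 29–33)

Step 29
Reactants: 24 1-phenyl-5-[({(1S,3aS,5R,8aS)-1,4,4,6-tetramethyl-1-[(triethylsilyl)oxy]-1,2,3,3a,4,5,8,8a-octahydroazulen-5-yl}methyl)sulfonyl]-1H-tetrazole; 40 (3S,5aS,6S,7S,9aR)-7-[(tert-butyldimethylsilyl)oxy]-6-formyl-2,2,5a-trimethyldecahydro-1-benzoxepin-3-yl acetate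
Product: 41 (3S,5aS,6S,7S,9aR)-7-[(tert-butyldimethylsilyl)oxy]-2,2,5a-trimethyl-6-[(E)-2-{(1S,3aS,5R,8aS)-1,4,4,6-tetramethyl-1-[(triethylsilyl)oxy]-1,2,3,3a,4,5,8,8a-octahydroazulen-5-yl}ethenyl]decahydro-1-benzoxepin-3-yl acetate
Conditions: KN(SiMe3)2, DME, −60 °C; then 40, −60 °C to rt
Reagents that add atoms: none
Why: Julia–Kocienski olefination (sulfonyl carbanion addition, Smiles rearrangement, loss of SO2 and tetrazolate) joins the two C15 halves; the alkene geometry is irrelevant because the bond is reduced next.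

Step 30
Reactants: 41 (3S,5aS,6S,7S,9aR)-7-[(tert-butyldimethylsilyl)oxy]-2,2,5a-trimethyl-6-[(E)-2-{(1S,3aS,5R,8aS)-1,4,4,6-tetramethyl-1-[(triethylsilyl)oxy]-1,2,3,3a,4,5,8,8a-octahydroazulen-5-yl}ethenyl]decahydro-1-benzoxepin-3-yl acetate
Product: 42 (3S,5aS,6S,7S,9aR)-7-[(tert-butyldimethylsilyl)oxy]-2,2,5a-trimethyl-6-(2-{(1S,3aS,5R,8aS)-1,4,4,6-tetramethyl-1-[(triethylsilyl)oxy]-1,2,3,3a,4,5,8,8a-octahydroazulen-5-yl}ethyl)decahydro-1-benzoxepin-3-yl acetate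
Conditions: 2-nitrobenzenesulfonohydrazide, Et3N, CH2Cl2, rt
Reagents that add atoms: none
Why: Diimide reduction is selective for the 1,2-disubstituted alkene over the trisubstituted ring alkene.

Step 31
Reactants: 42 (3S,5aS,6S,7S,9aR)-7-[(tert-butyldimethylsilyl)oxy]-2,2,5a-trimethyl-6-(2-{(1S,3aS,5R,8aS)-1,4,4,6-tetramethyl-1-[(triethylsilyl)oxy]-1,2,3,3a,4,5,8,8a-octahydroazulen-5-yl}ethyl)decahydro-1-benzoxepin-3-yl acetate
Product: 43 (3S,5aS,6S,7S,9aR)-7-hydroxy-6-{2-[(1S,3aS,5R,8aS)-1-hydroxy-1,4,4,6-tetramethyl-1,2,3,3a,4,5,8,8a-octahydroazulen-5-yl]ethyl}-2,2,5a-trimethyldecahydro-1-benzoxepin-3-yl acetate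
Conditions: HF·pyridine, pyridine, THF, 0 °C to rt
Reagents that add atoms: none
Why: Fluoride desilylation removes both silyl ethers and leaves the acetate in place.

Step 32
Reactants: 43 (3S,5aS,6S,7S,9aR)-7-hydroxy-6-{2-[(1S,3aS,5R,8aS)-1-hydroxy-1,4,4,6-tetramethyl-1,2,3,3a,4,5,8,8a-octahydroazulen-5-yl]ethyl}-2,2,5a-trimethyldecahydro-1-benzoxepin-3-yl acetate
Product: 44 (3S,5aS,6S,9aR)-6-{2-[(1S,3aS,5R,8aS)-1-hydroxy-1,4,4,6-tetramethyl-1,2,3,3a,4,5,8,8a-octahydroazulen-5-yl]ethyl}-2,2,5a-trimethyl-7-oxodecahydro-1-benzoxepin-3-yl acetate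
Conditions: Dess–Martin periodinane, NaHCO3, CH2Cl2, 0 °C
Reagents that add atoms: none
Why: Dess–Martin oxidation of the only secondary alcohol under buffered conditions avoids epimerising the adjacent C-6 centre.

Step 33
Reactants: 44 (3S,5aS,6S,9aR)-6-{2-[(1S,3aS,5R,8aS)-1-hydroxy-1,4,4,6-tetramethyl-1,2,3,3a,4,5,8,8a-octahydroazulen-5-yl]ethyl}-2,2,5a-trimethyl-7-oxodecahydro-1-benzoxepin-3-yl acetate
Product: 45 (3S,5aS,6S,7R,9aR)-6-{2-[(1S,3aS,5R,8aS)-1-hydroxy-1,4,4,6-tetramethyl-1,2,3,3a,4,5,8,8a-octahydroazulen-5-yl]ethyl}-2,2,5a,7-tetramethyldecahydro-1-benzoxepine-3,7-diol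
Conditions: MeMgBr (8 equiv), THF, −78 to 0 °C; aq. NH4Cl
Reagents that add atoms: methylmagnesium bromide, C[Mg]Br
Why: Grignard addition: axial approach to the ketone is blocked by the syn-axial angular methyl, so methyl enters equatorially and the tertiary hydroxyl ends axial (7R); the excess reagent cleaves the acetate.

## Compound list
1 | but-3-en-2-one | CC(=O)C=C | starting material
2 | 4-bromobutan-2-one | CC(=O)CCBr | intermediate
3 | 2-(2-bromoethyl)-2-methyl-1,3-dioxolane | CC1(CCBr)OCCO1 | intermediate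
4 | [2-(2-methyl-1,3-dioxolan-2-yl)ethyl]magnesium bromide | CC1(CC[Mg]Br)OCCO1 | intermediate
5 | [2-(2-methyl-1,3-dioxolan-2-yl)ethyl][(trimethylsilyl)methyl]zinc | CC1(CC[Zn]C[Si](C)(C)C)OCCO1 | intermediate
6 | 2-methylpropanal | CC(C)C=O | starting material
7 | pent-1-en-3-one | CCC(=O)C=C | starting material
8 | 2,2-dimethyl-5-oxoheptanal | CCC(=O)CCC(C)(C)C=O | intermediate
9 | 2,4,4-trimethylcyclohex-2-en-1-one | CC1=CC(C)(C)CCC1=O | intermediate
10 | 2,4,4-trimethylcyclohexa-2,5-dien-1-one | CC1=CC(C)(C)C=CC1=O | intermediate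
11 | [(trimethylsilyl)methyl]zinc (3S)-4,4,6-trimethyl-3-[2-(2-methyl-1,3-dioxolan-2-yl)ethyl]cyclohexa-1,5-dien-1-olate | CC1=CC(C)(C)[C@@H](CCC2(C)OCCO2)C=C1O[Zn]C[Si](C)(C)C | intermediate
12 | trimethyl({(3S)-4,4,6-trimethyl-3-[2-(2-methyl-1,3-dioxolan-2-yl)ethyl]cyclohexa-1,5-dien-1-yl}oxy)silane | CC1=CC(C)(C)[C@@H](CCC2(C)OCCO2)C=C1O[Si](C)(C)C | intermediate
13 | trimethyl({(1R,5S,6S)-2,4,4-trimethyl-5-[2-(2-methyl-1,3-dioxolan-2-yl)ethyl]bicyclo[4.1.0]hept-2-en-1-yl}oxy)silane | CC1=CC(C)(C)[C@@H](CCC2(C)OCCO2)[C@@H]3C[C@]13O[Si](C)(C)C | intermediate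
14 | (5R)-6-chloro-2,4,4-trimethyl-5-[2-(2-methyl-1,3-dioxolan-2-yl)ethyl]cyclohept-2-en-1-one (both C-6 epimers) | CC1=CC(C)(C)[C@@H](CCC2(C)OCCO2)C(Cl)CC1=O | intermediate
15 | (5S)-2,4,4-trimethyl-5-[2-(2-methyl-1,3-dioxolan-2-yl)ethyl]cyclohepta-2,6-dien-1-one | CC1=CC(C)(C)[C@@H](CCC2(C)OCCO2)C=CC1=O | intermediate
16 | (5S)-2,4,4-trimethyl-5-(3-oxobutyl)cyclohepta-2,6-dien-1-one | CC1=CC(C)(C)[C@@H](CCC(C)=O)C=CC1=O | intermediate
17 | (1S,3aS,8aS)-1-hydroxy-1,4,4,6-tetramethyl-2,3,3a,4,8,8a-hexahydroazulen-7(1H)-one | CC1=CC(C)(C)[C@H]2CC[C@](C)(O)[C@H]2CC1=O | intermediate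
18 | (1S,3aS,8aS)-1,4,4,6-tetramethyl-1-[(triethylsilyl)oxy]-2,3,3a,4,8,8a-hexahydroazulen-7(1H)-one | CC1=CC(C)(C)[C@H]2CC[C@](C)(O[Si](CC)(CC)CC)[C@H]2CC1=O | intermediate
19 | (1S,3aS,7R,8aS)-1,4,4,6-tetramethyl-1-[(triethylsilyl)oxy]-1,2,3,3a,4,7,8,8a-octahydroazulen-7-ol | CC1=CC(C)(C)[C@H]2CC[C@](C)(O[Si](CC)(CC)CC)[C@H]2C[C@H]1O | intermediate
20 | tributyl[({(1S,3aS,7R,8aS)-1,4,4,6-tetramethyl-1-[(triethylsilyl)oxy]-1,2,3,3a,4,7,8,8a-octahydroazulen-7-yl}oxy)methyl]stannane | CC1=CC(C)(C)[C@H]2CC[C@](C)(O[Si](CC)(CC)CC)[C@H]2C[C@H]1OC[Sn](CCCC)(CCCC)CCCC | intermediate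
21 | [({(1S,3aS,7R,8aS)-1,4,4,6-tetramethyl-1-[(triethylsilyl)oxy]-1,2,3,3a,4,7,8,8a-octahydroazulen-7-yl}oxy)methyl]lithium | CC1=CC(C)(C)[C@H]2CC[C@](C)(O[Si](CC)(CC)CC)[C@H]2C[C@H]1OC[Li] | intermediate
22 | {(1S,3aS,5R,8aS)-1,4,4,6-tetramethyl-1-[(triethylsilyl)oxy]-1,2,3,3a,4,5,8,8a-octahydroazulen-5-yl}methanol | CC1=CC[C@H]2[C@H](CC[C@]2(C)O[Si](CC)(CC)CC)C(C)(C)[C@@H]1CO | intermediate
23 | 1-phenyl-5-[({(1S,3aS,5R,8aS)-1,4,4,6-tetramethyl-1-[(triethylsilyl)oxy]-1,2,3,3a,4,5,8,8a-octahydroazulen-5-yl}methyl)sulfanyl]-1H-tetrazole | CC1=CC[C@H]2[C@H](CC[C@]2(C)O[Si](CC)(CC)CC)C(C)(C)[C@@H]1CSc1nnnn1-c1ccccc1 | intermediate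
24 | 1-phenyl-5-[({(1S,3aS,5R,8aS)-1,4,4,6-tetramethyl-1-[(triethylsilyl)oxy]-1,2,3,3a,4,5,8,8a-octahydroazulen-5-yl}methyl)sulfonyl]-1H-tetrazole | CC1=CC[C@H]2[C@H](CC[C@]2(C)O[Si](CC)(CC)CC)C(C)(C)[C@@H]1CS(=O)(=O)c1nnnn1-c1ccccc1 | intermediate
25 | 1,4-dioxane-2,5-diol (glycolaldehyde dimer) | OC1COC(O)CO1 | starting material
26 | [(tert-butyldimethylsilyl)oxy]acetaldehyde | CC(C)(C)[Si](C)(C)OCC=O | intermediate
27 | (2S)-2-[(tert-butyldimethylsilyl)oxy]-5-oxoheptanal | CCC(=O)CC[C@H](O[Si](C)(C)C(C)(C)C)C=O | intermediate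
28 | (4S)-4-[(tert-butyldimethylsilyl)oxy]-2-methylcyclohex-2-en-1-one | CC1=C[C@@H](O[Si](C)(C)C(C)(C)C)CCC1=O | intermediate
29 | chloromagnesium (3S,4S)-4-[(tert-butyldimethylsilyl)oxy]-3-{[dimethyl(phenyl)silyl]methyl}-2-methylcyclohex-1-en-1-olate | C[Si](C)(c1ccccc1)C[C@H]1C(C)=C(O[Mg]Cl)CC[C@@H]1O[Si](C)(C)C(C)(C)C | intermediate
30 | (2S,3S,4S)-4-[(tert-butyldimethylsilyl)oxy]-3-{[dimethyl(phenyl)silyl]methyl}-2-methyl-2-(prop-2-en-1-yl)cyclohexan-1-one | C[Si](C)(c1ccccc1)C[C@H]1[C@](C)(CC=C)C(=O)CC[C@@H]1O[Si](C)(C)C(C)(C)C | intermediate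
31 | (2S,3S,4S)-2-[3-(9-borabicyclo[3.3.1]nonan-9-yl)propyl]-4-[(tert-butyldimethylsilyl)oxy]-3-{[dimethyl(phenyl)silyl]methyl}-2-methylcyclohexan-1-one | C[Si](C)(c1ccccc1)C[C@H]1[C@](C)(CCCB2C3CCCC2CCC3)C(=O)CC[C@@H]1O[Si](C)(C)C(C)(C)C | intermediate
32 | (2S,3S,4S)-4-[(tert-butyldimethylsilyl)oxy]-3-{[dimethyl(phenyl)silyl]methyl}-2-(3-hydroxypropyl)-2-methylcyclohexan-1-one | C[Si](C)(c1ccccc1)C[C@H]1[C@](C)(CCCO)C(=O)CC[C@@H]1O[Si](C)(C)C(C)(C)C | intermediate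
33 | 3-[(1S,2S,3S)-3-[(tert-butyldimethylsilyl)oxy]-2-{[dimethyl(phenyl)silyl]methyl}-1-methyl-6-oxocyclohexyl]propanal | C[Si](C)(c1ccccc1)C[C@H]1[C@](C)(CCC=O)C(=O)CC[C@@H]1O[Si](C)(C)C(C)(C)C | intermediate
34 | (2S,3S,4S)-4-[(tert-butyldimethylsilyl)oxy]-3-{[dimethyl(phenyl)silyl]methyl}-2-methyl-2-(4-methylpent-3-en-1-yl)cyclohexan-1-one | C[Si](C)(c1ccccc1)C[C@H]1[C@](C)(CCC=C(C)C)C(=O)CC[C@@H]1O[Si](C)(C)C(C)(C)C | intermediate
35 | (1R,2S,3S,4S)-4-[(tert-butyldimethylsilyl)oxy]-3-{[dimethyl(phenyl)silyl]methyl}-2-methyl-2-(4-methylpent-3-en-1-yl)cyclohexan-1-ol | C[Si](C)(c1ccccc1)C[C@H]1[C@](C)(CCC=C(C)C)[C@H](O)CC[C@@H]1O[Si](C)(C)C(C)(C)C | intermediate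
36 | (1R,2S,3S,4S)-4-[(tert-butyldimethylsilyl)oxy]-2-{2-[(2S)-3,3-dimethyloxiran-2-yl]ethyl}-3-{[dimethyl(phenyl)silyl]methyl}-2-methylcyclohexan-1-ol | C[Si](C)(c1ccccc1)C[C@H]1[C@](C)(CC[C@@H]2OC2(C)C)[C@H](O)CC[C@@H]1O[Si](C)(C)C(C)(C)C | intermediate
37 | (3S,5aS,6S,7S,9aR)-7-[(tert-butyldimethylsilyl)oxy]-6-{[dimethyl(phenyl)silyl]methyl}-2,2,5a-trimethyldecahydro-1-benzoxepin-3-ol | C[Si](C)(c1ccccc1)C[C@H]1[C@]2(C)CC[C@H](O)C(C)(C)O[C@@H]2CC[C@@H]1O[Si](C)(C)C(C)(C)C | intermediate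
38 | (3S,5aS,6S,7S,9aR)-7-[(tert-butyldimethylsilyl)oxy]-6-{[dimethyl(phenyl)silyl]methyl}-2,2,5a-trimethyldecahydro-1-benzoxepin-3-yl acetate | C[Si](C)(c1ccccc1)C[C@H]1[C@]2(C)CC[C@H](OC(C)=O)C(C)(C)O[C@@H]2CC[C@@H]1O[Si](C)(C)C(C)(C)C | intermediate
39 | (3S,5aS,6R,7S,9aR)-7-[(tert-butyldimethylsilyl)oxy]-6-(hydroxymethyl)-2,2,5a-trimethyldecahydro-1-benzoxepin-3-yl acetate | OC[C@H]1[C@]2(C)CC[C@H](OC(C)=O)C(C)(C)O[C@@H]2CC[C@@H]1O[Si](C)(C)C(C)(C)C | intermediate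
40 | (3S,5aS,6S,7S,9aR)-7-[(tert-butyldimethylsilyl)oxy]-6-formyl-2,2,5a-trimethyldecahydro-1-benzoxepin-3-yl acetate | O=C[C@H]1[C@]2(C)CC[C@H](OC(C)=O)C(C)(C)O[C@@H]2CC[C@@H]1O[Si](C)(C)C(C)(C)C | intermediate
41 | (3S,5aS,6S,7S,9aR)-7-[(tert-butyldimethylsilyl)oxy]-2,2,5a-trimethyl-6-[(E)-2-{(1S,3aS,5R,8aS)-1,4,4,6-tetramethyl-1-[(triethylsilyl)oxy]-1,2,3,3a,4,5,8,8a-octahydroazulen-5-yl}ethenyl]decahydro-1-benzoxepin-3-yl acetate | CC1=CC[C@H]2[C@H](CC[C@]2(C)O[Si](CC)(CC)CC)C(C)(C)[C@@H]1/C=C/[C@H]1[C@]2(C)CC[C@H](OC(C)=O)C(C)(C)O[C@@H]2CC[C@@H]1O[Si](C)(C)C(C)(C)C | intermediate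
42 | (3S,5aS,6S,7S,9aR)-7-[(tert-butyldimethylsilyl)oxy]-2,2,5a-trimethyl-6-(2-{(1S,3aS,5R,8aS)-1,4,4,6-tetramethyl-1-[(triethylsilyl)oxy]-1,2,3,3a,4,5,8,8a-octahydroazulen-5-yl}ethyl)decahydro-1-benzoxepin-3-yl acetate | CC1=CC[C@H]2[C@H](CC[C@]2(C)O[Si](CC)(CC)CC)C(C)(C)[C@@H]1CC[C@H]1[C@]2(C)CC[C@H](OC(C)=O)C(C)(C)O[C@@H]2CC[C@@H]1O[Si](C)(C)C(C)(C)C | intermediate
43 | (3S,5aS,6S,7S,9aR)-7-hydroxy-6-{2-[(1S,3aS,5R,8aS)-1-hydroxy-1,4,4,6-tetramethyl-1,2,3,3a,4,5,8,8a-octahydroazulen-5-yl]ethyl}-2,2,5a-trimethyldecahydro-1-benzoxepin-3-yl acetate | CC1=CC[C@H]2[C@H](CC[C@]2(C)O)C(C)(C)[C@@H]1CC[C@H]1[C@]2(C)CC[C@H](OC(C)=O)C(C)(C)O[C@@H]2CC[C@@H]1O | intermediate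
44 | (3S,5aS,6S,9aR)-6-{2-[(1S,3aS,5R,8aS)-1-hydroxy-1,4,4,6-tetramethyl-1,2,3,3a,4,5,8,8a-octahydroazulen-5-yl]ethyl}-2,2,5a-trimethyl-7-oxodecahydro-1-benzoxepin-3-yl acetate | CC1=CC[C@H]2[C@H](CC[C@]2(C)O)C(C)(C)[C@@H]1CC[C@H]1[C@]2(C)CC[C@H](OC(C)=O)C(C)(C)O[C@@H]2CCC1=O | intermediate
45 | (3S,5aS,6S,7R,9aR)-6-{2-[(1S,3aS,5R,8aS)-1-hydroxy-1,4,4,6-tetramethyl-1,2,3,3a,4,5,8,8a-octahydroazulen-5-yl]ethyl}-2,2,5a,7-tetramethyldecahydro-1-benzoxepine-3,7-diol | CC1=CC[C@H]2[C@H](CC[C@]2(C)O)C(C)(C)[C@@H]1CC[C@H]1[C@]2(C)CC[C@H](O)C(C)(C)O[C@@H]2CC[C@@]1(C)O | target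

## Step count and weak points
Total step count: 33. Longest linear sequence: 18 (steps 3–15 then 29–33; the paths through steps 1, 2, 5–15 and through steps 16–28 are equally long).

Step 9 (SmI2 closure of the cyclopentanol). The cross-conjugated dienone is itself easily reduced, so over-reduction or dimerisation may compete with cyclisation. The fallback sets out from 16 and comes back at 17, replacing ketyl chemistry with a hydrogen-atom-transfer radical cyclisation. The methyl ketone is silylated (LiN(i-Pr)2, t-BuMe2SiCl, HMPA, THF, −78 °C) to the enol ether (5S)-5-{3-[(tert-butyldimethylsilyl)oxy]but-3-en-1-yl}-2,4,4-trimethylcyclohepta-2,6-dien-1-one F1. Fe(acac)3 and PhSiH3 in EtOH at 60 °C turn the enol ether into an α-silyloxy tertiary radical that closes 5-exo onto the enone β-carbon, giving (1S,3aS,8aS)-1-[(tert-butyldimethylsilyl)oxy]-1,4,4,6-tetramethyl-2,3,3a,4,8,8a-hexahydroazulen-7(1H)-one F2. The cis fusion is enforced by the tether, but the C-1 configuration is less secure than with SmI2 and the epimer would have to be separated. Bu4NF then releases 17.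

Step 25 (7-endo epoxide opening). The 6-exo mode, giving a tetrahydropyran carrying a 2-hydroxypropan-2-yl group, and hydride-shift rearrangement of the epoxide are the likely competitors. The fallback sets out from 36 and comes back at 37, and removes the regiochemical choice. Diethylaluminium 2,2,6,6-tetramethylpiperidide (toluene, 0 °C) isomerises the epoxide to the allylic alcohol (1R,2S,3S,4S)-4-[(tert-butyldimethylsilyl)oxy]-3-{[dimethyl(phenyl)silyl]methyl}-2-[(3S)-3-hydroxy-4-methylpent-4-en-1-yl]-2-methylcyclohexan-1-ol F3 with retention at the carbinol carbon. Hg(OCOCF3)2 in CH2Cl2 then effects a 7-exo Markovnikov oxymercuration, for which the only competing ring size would be eight, giving the organomercurial (3S,5aS,6S,7S,9aR)-7-[(tert-butyldimethylsilyl)oxy]-6-{[dimethyl(phenyl)silyl]methyl}-2,5a-dimethyl-2-{[(trifluoroacetoxy)mercurio]methyl}decahydro-1-benzoxepin-3-ol F4. Demercuration with NaBH4 and NaOH turns the CH2Hg group into the second methyl and delivers 37.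

Step 29 (Julia–Kocienski union). Both partners are hindered next to the reacting carbons, so sulfone self-condensation or a stalled addition is possible. The fallback sets out from 22 and 40 and comes back at 42, using carbonyl addition and radical deoxygenation instead and skipping the alkene altogether. Alcohol 22 is converted (I2, PPh3, imidazole) into triethyl{[(1S,3aS,5R,8aS)-5-(iodomethyl)-1,4,4,6-tetramethyl-1,2,3,3a,4,5,8,8a-octahydroazulen-1-yl]oxy}silane F5. Iodine–lithium exchange (t-BuLi, Et2O, −78 °C) and transmetalation with MgBr2·OEt2 give an alkylmagnesium that adds to aldehyde 40 without touching the acetate. The product is (3S,5aS,7S,9aR)-7-[(tert-butyldimethylsilyl)oxy]-6-(1-hydroxy-2-{(1S,3aS,5R,8aS)-1,4,4,6-tetramethyl-1-[(triethylsilyl)oxy]-1,2,3,3a,4,5,8,8a-octahydroazulen-5-yl}ethyl)-2,2,5a-trimethyldecahydro-1-benzoxepin-3-yl acetate F6, with C-6 as in 40 and both carbinol epimers usable. It is converted (NaH, CS2, MeI) into its O-alkyl S-methyl carbonodithioate F7, and Barton–McCombie reduction (Bu3SnH, AIBN, toluene, 80 °C) gives 42.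

## Further compounds
F1 | step 9 | (5S)-5-{3-[(tert-butyldimethylsilyl)oxy]but-3-en-1-yl}-2,4,4-trimethylcyclohepta-2,6-dien-1-one | CC1=CC(C)(C)[C@@H](CCC(=C)O[Si](C)(C)C(C)(C)C)C=CC1=O
F2 | step 9 | (1S,3aS,8aS)-1-[(tert-butyldimethylsilyl)oxy]-1,4,4,6-tetramethyl-2,3,3a,4,8,8a-hexahydroazulen-7(1H)-one | CC1=CC(C)(C)[C@H]2CC[C@](C)(O[Si](C)(C)C(C)(C)C)[C@H]2CC1=O
F3 | step 25 | (1R,2S,3S,4S)-4-[(tert-butyldimethylsilyl)oxy]-3-{[dimethyl(phenyl)silyl]methyl}-2-[(3S)-3-hydroxy-4-methylpent-4-en-1-yl]-2-methylcyclohexan-1-ol | C[Si](C)(c1ccccc1)C[C@H]1[C@](C)(CC[C@H](O)C(C)=C)[C@H](O)CC[C@@H]1O[Si](C)(C)C(C)(C)C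
F4 | step 25 | (3S,5aS,6S,7S,9aR)-7-[(tert-butyldimethylsilyl)oxy]-6-{[dimethyl(phenyl)silyl]methyl}-2,5a-dimethyl-2-{[(trifluoroacetoxy)mercurio]methyl}decahydro-1-benzoxepin-3-ol (both C-2 epimers) | C[Si](C)(c1ccccc1)C[C@H]1[C@]2(C)CC[C@H](O)C(C)(C[Hg]OC(=O)C(F)(F)F)O[C@@H]2CC[C@@H]1O[Si](C)(C)C(C)(C)C
F5 | step 29 | triethyl{[(1S,3aS,5R,8aS)-5-(iodomethyl)-1,4,4,6-tetramethyl-1,2,3,3a,4,5,8,8a-octahydroazulen-1-yl]oxy}silane | CC1=CC[C@H]2[C@H](CC[C@]2(C)O[Si](CC)(CC)CC)C(C)(C)[C@@H]1CI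
F6 | step 29 | (3S,5aS,7S,9aR)-7-[(tert-butyldimethylsilyl)oxy]-6-(1-hydroxy-2-{(1S,3aS,5R,8aS)-1,4,4,6-tetramethyl-1-[(triethylsilyl)oxy]-1,2,3,3a,4,5,8,8a-octahydroazulen-5-yl}ethyl)-2,2,5a-trimethyldecahydro-1-benzoxepin-3-yl acetate (C-6 as in 40; both carbinol epimers) | CC1=CC[C@H]2[C@H](CC[C@]2(C)O[Si](CC)(CC)CC)C(C)(C)[C@@H]1CC(O)[C@H]1[C@]2(C)CC[C@H](OC(C)=O)C(C)(C)O[C@@H]2CC[C@@H]1O[Si](C)(C)C(C)(C)C
F7 | step 29 | O-alkyl S-methyl carbonodithioate (xanthate) of F6 | CC1=CC[C@H]2[C@H](CC[C@]2(C)O[Si](CC)(CC)CC)C(C)(C)[C@@H]1CC(OC(=S)SC)[C@H]1[C@]2(C)CC[C@H](OC(C)=O)C(C)(C)O[C@@H]2CC[C@@H]1O[Si](C)(C)C(C)(C)C
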